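**Retrosynthetic overview** (tetralin numbering of the target is used for all ring B intermediates)

1. Ring A (C4a, C5–C8, C8a) has H at C5 and C8, OMe at C6 and C7 and no stereocentre. It is cut at C4a–C5 and C8–C8a: 2,3-dimethoxybuta-1,3-diene adds across a C4a≡C8a triple bond of a ring B cyclohexyne that already carries C1 (aryl), C2 and C3, and DDQ then aromatises.
2. The cyclohexyne comes from a vicinal pair, triflate on C8a and Me3Si on C4a, made regiospecifically by conjugate hydride addition to a 2-silyl enone (C8a=O, C4a(Si)=C4) and O-triflation of the enolate.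
3. The 2-silyl enone comes from a ring B vinylsilane by a singlet-oxygen ene reaction. Ring B is formed first, by Diels–Alder reaction of a 1-aryl-3-silylbutadiene with di-menthyl fumarate, which sets C2 and C3. C1, α to the ketone, is set by equilibration while the two CH2O arms are locked diequatorial in a trans-fused ketal.
4. The aryl group arrives with the diene rather than by cuprate addition to a 4,5-trans enone, because a cuprate would enter anti to the C3 arm and give the C1 epimer. The ketal is exchanged for the two methyl ethers at the end.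
5. Order of ring formation: ring B (step 3), then ring A (step 8, aromatised in step 9).

Key step: step 8

Assumption: the fumarate cycloaddition is taken to follow the facial sense known for simple dienes ((1R,2S,5R)-menthyl esters giving the (1S,2S)-diester), so the (1R,2S,5R)-menthyl ester is used; if the aryl silyl diene reacted with the opposite sense, the enantiomeric fumarate would be used with no other change.

**Step 1**
Reactants: 1 4-ethynyl-1,2-dimethoxybenzene
Product: 2 2-[(E)-2-(3,4-dimethoxyphenyl)ethenyl]-4,4,5,5-tetramethyl-1,3,2-dioxaborolane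
Conditions: HBpin (1.2 equiv), Cp2Zr(H)Cl (5 mol %), Et3N (10 mol %), neat, 60 °C
Reagents that add atoms: pinacolborane, [H]B1OC(C)(C)C(C)(C)O1
Why: Zirconocene-catalysed syn-hydroboration of the terminal alkyne places boron on the terminal carbon and gives the (E)-alkenylboronate.

**Step 2**
Reactants: 2 the (E)-alkenylboronate; 3 (1-bromoethenyl)trimethylsilane
Product: 4 [(3E)-4-(3,4-dimethoxyphenyl)buta-1,3-dien-2-yl]trimethylsilane
Conditions: Pd(PPh3)4 (3 mol %), K3PO4, 1,4-dioxane/H2O, 80 °C
Reagents that add atoms: none
Why: Suzuki–Miyaura coupling of the alkenylboronate with the 1-silylvinyl bromide proceeds with retention of the E geometry and leaves the C–Si bond intact under aqueous phosphate.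

**Step 3**
Reactants: 4 the aryl silyl diene; 5 di-(1R,2S,5R)-menthyl fumarate
Product: 6 di-(1R,2S,5R)-menthyl (1S,2S)-3-(3,4-dimethoxyphenyl)-5-(trimethylsilyl)cyclohex-4-ene-1,2-dicarboxylate (ring B; both epimers at the aryl carbon, future C1)
Conditions: Et2AlCl (1.5 equiv), toluene, −78 → −20 °C
Reagents that add atoms: none
Why: Lewis acid-promoted Diels–Alder reaction of a chiral fumarate: the E dienophile gives the trans-diester and the menthyl groups of the aluminium-bound fumarate shield one face, which sets C2 and C3, while C1 forms as both epimers (either ester can sit endo) and is corrected in step 6.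

**Step 4**
Reactants: 6 the di-menthyl diester
Product: 7 [(1S,2S)-3-(3,4-dimethoxyphenyl)-5-(trimethylsilyl)cyclohex-4-ene-1,2-diyl]dimethanol (both C1 epimers)
Conditions: LiAlH4, THF, 0 °C → reflux
Reagents that add atoms: none
Why: Hydride reduction of both hindered esters to primary alcohols releases the auxiliary and does not touch the stereocentres.

**Step 5**
Reactants: 7 the diol
Product: 8 isopropylidene ketal of 7, trans-fused 6-(3,4-dimethoxyphenyl)-3,3-dimethyl-8-(trimethylsilyl)-1,5,5a,6,9,9a-hexahydro-3H-2,4-benzodioxepine (both C1 epimers)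
Conditions: Me2C(OMe)2, PPTS (cat.), CH2Cl2, 23 °C
Reagents that add atoms: 2,2-dimethoxypropane, COC(C)(C)OC
Why: Acid-catalysed transketalisation closes a 2,2-dimethyl-1,3-dioxepane across the 1,4-diol, which protects both hydroxyls and, being trans-fused, holds the two CH2O arms diequatorial for step 6.

**Step 6**
Reactants: 8 the vinylsilane ketal
Product: 11 all-trans 2-silyl enone, 6-(3,4-dimethoxyphenyl)-3,3-dimethyl-8-(trimethylsilyl)-1,5,5a,9a-tetrahydro-3H-2,4-benzodioxepin-7(6H)-one (C8a=O, C4a(SiMe3)=C4; aryl trans to the C2 arm), via allylic hydroperoxide 9 (not isolated), via enone epimer mixture 10 (not isolated)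
Conditions: O2, tetraphenylporphyrin (cat.), hν (visible), CH2Cl2, 0 °C; then Ac2O, pyridine, DMAP (cat.), 0 → 23 °C; then DBU (0.2 equiv), toluene, 23 °C
Reagents that add atoms: dioxygen, O=O
Why: Schenck ene reaction of a vinylsilane, in which singlet oxygen bonds to the carbon β to silicon (C8a) and takes hydrogen from the CH2 geminal to silicon (C4), followed by Kornblum–DeLaMare dehydration of the hydroperoxide, gives the 2-silyl enone, and DBU then equilibrates the benzylic α′ centre C1 through the cross-conjugated dienolate to the isomer with equatorial aryl trans to the C2 arm, because with both arms held equatorial by the ketal the only alternative carries an axial aryl group.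

**Step 7**
Reactants: 11 the all-trans 2-silyl enone
Product: 13 6-(3,4-dimethoxyphenyl)-3,3-dimethyl-8-(trimethylsilyl)-1,5,5a,6,9,9a-hexahydro-3H-2,4-benzodioxepin-7-yl trifluoromethanesulfonate (triflate on C8a, Me3Si on C4a, all-trans), via lithium enolate 12 (not isolated)
Conditions: LiBH(s-Bu)3 (1.05 equiv), THF, −78 °C (enone added to the hydride); then N-(5-chloropyridin-2-yl)bis(trifluoromethanesulfonyl)imide, −78 → 0 °C
Reagents that add atoms: N-(5-chloropyridin-2-yl)bis(trifluoromethanesulfonyl)imide, O=S(=O)(N(c1ccc(Cl)cn1)S(=O)(=O)C(F)(F)F)C(F)(F)F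
Why: Conjugate hydride addition to a 2-silylcyclohexenone gives the C8a–C4a enolate regiospecifically and this is O-triflated in the same flask, so the silyl/triflate pair can only flank the future triple bond; C4 becomes CH2 (no new stereocentre) and C1 is kept because the enolate forms away from it, without excess ketone, and is trapped cold.

**Step 8**
Reactants: 13 the silyl triflate; 14 2,3-dimethoxybuta-1,3-diene
Product: 16 isopropylidene ketal of [(1R,2S,3S)-1-(3,4-dimethoxyphenyl)-6,7-dimethoxy-1,2,3,4,5,8-hexahydronaphthalene-2,3-diyl]dimethanol (ketal-protected 5,8-dihydro precursor of the target), via cyclohexyne 15 (not isolated)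
Conditions: CsF (3 equiv), 14 (5 equiv), MeCN, 23 °C
Reagents that add atoms: none
Why: Proposed new method: fluoride attacks the trimethylsilyl group on C4a and triflate is expelled from C8a, giving the strained cyclohexyne 15, whose bent, low-lying π* orbital is trapped by the s-cis conformer of the electron-rich diene in a concerted (4+2) cycloaddition. The closest known reactions are the Diels–Alder trapping of fluoride-generated cyclohexynes by furan-type dienes, 2-pyrones and cyclopentadienones, and of arynes by acyclic dienes; an acyclic 2,3-dialkoxybutadiene has not been shown with a cyclohexyne. Ring A closes in this one step as a cyclohexa-1,4-diene, by a (4+2) annulation onto the C4a–C8a edge of ring B that forms both C4a–C5 and C8–C8a. No stereocentre is created, and C1, C2 and C3 are not involved. No regio- or facial selectivity is needed, because the diene is symmetric and the triple bond is fixed between C4a and C8a by the vicinal silyl/triflate pair. The selectivity that is needed is (4+2) over (2+2), ene and oligomerisation pathways, and it is secured by using the diene in excess and by the two 2-alkoxy groups, which raise the diene HOMO and favour the s-cis form.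

**Step 9**
Reactants: 16 the cyclohexa-1,4-diene
Product: 17 isopropylidene ketal of [(1R,2S,3S)-1-(3,4-dimethoxyphenyl)-6,7-dimethoxy-1,2,3,4-tetrahydronaphthalene-2,3-diyl]dimethanol
Conditions: DDQ (1.05 equiv), CH2Cl2, 0 °C
Reagents that add atoms: none
Why: Dehydrogenation of the cyclohexa-1,4-diene by DDQ (hydride abstraction from a doubly allylic CH2, then proton loss) is driven by aromatisation and should leave C1–C3 and the ketal untouched at 0 °C.

**Step 10**
Reactants: 17 the tetralin ketal
Product: 18 [(1R,2S,3S)-1-(3,4-dimethoxyphenyl)-6,7-dimethoxy-1,2,3,4-tetrahydronaphthalene-2,3-diyl]dimethanol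
Conditions: AcOH/H2O/THF (3:1:1), 40 °C
Reagents that add atoms: none
Why: Acid-catalysed hydrolysis of the seven-membered ketal releases the 1,4-diol without involving any stereocentre.

**Step 11**
Reactants: 18 the diol
Product: 19 phyltetralin, (1R,2S,3S)-1-(3,4-dimethoxyphenyl)-6,7-dimethoxy-2,3-bis(methoxymethyl)-1,2,3,4-tetrahydronaphthalene
Conditions: NaH, MeI, THF/DMF, 0 → 23 °C
Reagents that add atoms: iodomethane, CI
Why: Williamson etherification of both primary alkoxides with iodomethane completes the target without involving any stereocentre.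

**Compound list**

1 | 4-ethynyl-1,2-dimethoxybenzene | C#Cc1ccc(OC)c(OC)c1 | starting material
2 | 2-[(E)-2-(3,4-dimethoxyphenyl)ethenyl]-4,4,5,5-tetramethyl-1,3,2-dioxaborolane | COc1ccc(/C=C/B2OC(C)(C)C(C)(C)O2)cc1OC | intermediate
3 | (1-bromoethenyl)trimethylsilane | C=C(Br)[Si](C)(C)C | starting material
4 | [(3E)-4-(3,4-dimethoxyphenyl)buta-1,3-dien-2-yl]trimethylsilane | C=C([Si](C)(C)C)/C=C/c1ccc(OC)c(OC)c1 | intermediate
5 | di-(1R,2S,5R)-menthyl fumarate | CC(C)[C@@H]1CC[C@@H](C)C[C@H]1OC(=O)/C=C/C(=O)O[C@@H]1C[C@H](C)CC[C@H]1C(C)C | starting material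
6 | di-(1R,2S,5R)-menthyl (1S,2S)-3-(3,4-dimethoxyphenyl)-5-(trimethylsilyl)cyclohex-4-ene-1,2-dicarboxylate, aryl carbon as both epimers | O=C(O[C@@H]1C[C@H](C)CC[C@H]1C(C)C)[C@H]1CC([Si](C)(C)C)=CC(c2ccc(OC)c(OC)c2)[C@@H]1C(=O)O[C@@H]1C[C@H](C)CC[C@H]1C(C)C | intermediate
7 | [(1S,2S)-3-(3,4-dimethoxyphenyl)-5-(trimethylsilyl)cyclohex-4-ene-1,2-diyl]dimethanol, aryl carbon as both epimers | OC[C@H]1CC([Si](C)(C)C)=CC(c2ccc(OC)c(OC)c2)[C@@H]1CO | intermediate
8 | isopropylidene ketal of 7 (trans-fused 2,2-dimethyl-1,3-dioxepane), aryl carbon as both epimers | CC1(C)OC[C@H]2CC([Si](C)(C)C)=CC(c3ccc(OC)c(OC)c3)[C@@H]2CO1 | intermediate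
9 | allylic hydroperoxide (OOH on C8a, C4a(SiMe3)=C4), mixture at C1 and C8a | CC1(C)OC[C@H]2C=C([Si](C)(C)C)C(OO)C(c3ccc(OC)c(OC)c3)[C@@H]2CO1 | intermediate
10 | 2-silyl enone, both C1 epimers | CC1(C)OC[C@H]2C=C([Si](C)(C)C)C(=O)C(c3ccc(OC)c(OC)c3)[C@@H]2CO1 | intermediate
11 | all-trans 2-silyl enone (aryl trans to the C2 arm, arms trans) | CC1(C)OC[C@H]2C=C([Si](C)(C)C)C(=O)[C@@H](c3ccc(OC)c(OC)c3)[C@@H]2CO1 | intermediate
12 | lithium enolate (O on C8a, C8a=C4a, Me3Si on C4a) | [Li+].CC1(C)OC[C@H]2CC([Si](C)(C)C)=C([O-])[C@@H](c3ccc(OC)c(OC)c3)[C@@H]2CO1 | intermediate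
13 | silyl triflate (OTf on C8a, Me3Si on C4a, all-trans) | CC1(C)OC[C@H]2CC([Si](C)(C)C)=C(OS(=O)(=O)C(F)(F)F)[C@@H](c3ccc(OC)c(OC)c3)[C@@H]2CO1 | intermediate
14 | 2,3-dimethoxybuta-1,3-diene | C=C(OC)C(OC)=C | starting material
15 | ring B cyclohexyne (C4a≡C8a) | CC1(C)OC[C@H]2CC#C[C@@H](c3ccc(OC)c(OC)c3)[C@@H]2CO1 | intermediate
16 | isopropylidene ketal of the (1R,2S,3S)-5,8-dihydro diol | CC1(C)OC[C@H]2CC3=C(CC(OC)=C(OC)C3)[C@@H](c4ccc(OC)c(OC)c4)[C@@H]2CO1 | intermediate
17 | isopropylidene ketal of diol 18 | CC1(C)OC[C@H]2Cc3cc(OC)c(OC)cc3[C@@H](c4ccc(OC)c(OC)c4)[C@@H]2CO1 | intermediate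
18 | [(1R,2S,3S)-1-(3,4-dimethoxyphenyl)-6,7-dimethoxy-1,2,3,4-tetrahydronaphthalene-2,3-diyl]dimethanol | OC[C@H]1Cc2cc(OC)c(OC)cc2[C@@H](c2ccc(OC)c(OC)c2)[C@@H]1CO | intermediate
19 | phyltetralin | COC[C@H]1Cc2cc(OC)c(OC)cc2[C@@H](c2ccc(OC)c(OC)c2)[C@@H]1COC | target

**Step count**

Total: 11 steps. Longest linear sequence: 11 steps (1 → 19).

**Steps most likely to fail**

Step 8 (proposed new method). The cyclohexyne may be consumed by stepwise (2+2) addition to an enol ether double bond of the diene, by ene reaction or by oligomerisation before the (4+2) addition occurs, because the acyclic diene is only partly in its s-cis form. The fallback sets out from 13 and uses known chemistry. The same cyclohexyne is generated with CsF in MeCN in the presence of 3,4-dimethoxyfuran; furan-type dienes are established traps for fluoride-generated cyclohexynes. This should give the oxygen-bridged cycloadduct F1 (either orientation of the bridge serves). Removal of the bridge with low-valent titanium (TiCl4, LiAlH4, Et3N, THF, reflux) aromatises ring A and comes back to the route at 17; steps 10 and 11 follow unchanged.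

Step 7. Proton transfer from the acidic benzylic C1–H of unreacted enone to the new enolate, or drift of the enolate towards the aryl-conjugated isomer, would scramble both the enolate position and C1; 1,2-reduction could also compete. The fallback sets out from 11. Neutral 1,4-hydrosilylation (Et3SiH, RhCl(PPh3)3 cat., THF, 50 °C) should give the triethylsilyl enol ether F2, so that no enolate coexists with ketone. MeLi (THF, 0 °C) then cleaves the O–Si bond and comes back to the route at the lithium enolate 12, which is triflated as in step 7 to give 13.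

Step 6. The ene reaction may abstract the benzylic C1–H instead (oxygen adding to the silicon-bearing carbon), the vinylsilane may react too slowly so that the dimethoxyarene is photo-oxidised, or C1 may not equilibrate fully. The fallback sets out from 8. Buffered epoxidation (mCPBA, NaHCO3, CH2Cl2) should give the epoxysilane F3. Sodium benzeneselenolate (from (PhSe)2 and NaBH4 in EtOH) opens it at the silicon-bearing carbon to give the hydroxy selenide F4. H2O2 with pyridine then triggers selenoxide syn-elimination towards C4 and gives the 2-silyl allylic alcohol F5. Dess–Martin oxidation comes back to the route at the enone mixture 10, which DBU equilibrates to 11.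

**Further compounds**

F1 | step 8 | 5,8-epoxy-5,8-dihydro analogue of 17 (oxygen bridge between C5 and C8, OMe on C6 and C7) | CC1(C)OC[C@H]2CC3=C(C4OC3C(OC)=C4OC)[C@@H](c5ccc(OC)c(OC)c5)[C@@H]2CO1
F2 | step 7 | triethylsilyl enol ether of the 2-silyl ketone (OSiEt3 on C8a, Me3Si on C4a) | CC1(C)OC[C@H]2CC([Si](C)(C)C)=C(O[Si](CC)(CC)CC)[C@@H](c3ccc(OC)c(OC)c3)[C@@H]2CO1
F3 | step 6 | epoxysilane of 8 (epoxide across C4a–C8a) | CC1(C)OC[C@H]2CC3([Si](C)(C)C)OC3C(c4ccc(OC)c(OC)c4)[C@@H]2CO1
F4 | step 6 | β-hydroxy selenide (PhSe and Me3Si on C4a, OH on C8a) | CC1(C)OC[C@H]2CC([Si](C)(C)C)([Se]c3ccccc3)C(O)C(c4ccc(OC)c(OC)c4)[C@@H]2CO1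
F5 | step 6 | 2-silyl allylic alcohol (OH on C8a, C4a(SiMe3)=C4) | CC1(C)OC[C@H]2C=C([Si](C)(C)C)C(O)C(c3ccc(OC)c(OC)c3)[C@@H]2CO1
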